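## Retrosynthetic overview

1. The target comes from a MOM/TES-protected precursor by two late ortho-formylations and one acid unmasking; before that, equatorial MeLi addition to a C4 ketone and hydrogenation of a C2=C3 enone.
2. The C1–C9′ bond is made by γ-alkylation of the silyl dienol ether of a trans-fused 2-en-4-one with a Cr(CO)3-stabilised benzylic cation (retention at C9′, attack anti to the C10 methyl).
3. The cation precursor, an (R)-benzylic acetate Cr(CO)3 complex, is built in six steps from phloroglucinol (MOM protection, lithiation/isovaleraldehyde, oxidation, CBS reduction, complexation, acetylation).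
4. The decalenone comes from a ring A enone by C3→C4 carbonyl transposition; that enone is closed by intramolecular aldol condensation of a 1,5-diketone made from (S)-carvone, MVK and a chiral-imine Michael addition.
5. Ring order: ring B from carvone (chiral pool), ring A by the intramolecular aldol, arene from phloroglucinol.

Assumption: names use eudesmane numbering (C1–C10 decalin, C11 the side-chain carbinol carbon, C9′ the benzylic carbon), and η6-arene–Cr(CO)3 complexes are written in SMILES as ligand, three CO and Cr joined by dots.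

## Route

Step 1
Reactants: 1 (S)-(+)-carvone
Product: 2 (2S,5S)-dihydrocarvone (trans isomer drawn; the 2-epimer formed alongside is carried on as well)
Conditions: Zn dust, KOH, EtOH/H2O, reflux
Reagents that add atoms: none
Why: Dissolving-metal conjugate reduction saturates only the enone C=C and leaves the isopropenyl group and the C5 stereocentre untouched, while the C2 epimer ratio is irrelevant because C2 becomes sp2 in the next step.

Step 2
Reactants: 2 dihydrocarvone; 3 (S)-(−)-1-phenylethylamine; 4 methyl vinyl ketone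
Product: 7 (2R,5S)-2-methyl-2-(3-oxobutyl)-5-(prop-1-en-2-yl)cyclohexan-1-one, via imine 5 (not isolated), via Michael adduct imine 6 (not isolated)
Conditions: 3, TsOH (cat.), toluene, Dean–Stark, reflux; then 4, THF, 40 °C, 3 d; then 10% aq AcOH, rt
Reagents that add atoms: water, SMILES O
Why: Chiral-imine (secondary enamine) Michael addition in which the more substituted enamine tautomer of 5 adds to MVK through an aza-ene-like transition state on the face anti to the phenyl group of the (S)-auxiliary, setting the quaternary centre (2R, the future C10) with methyl cis to isopropenyl, after which mild acid hydrolysis releases the 1,5-diketone and the auxiliary.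

Step 3
Reactants: 7 1,5-diketone
Product: 9 (7S,10R)-15-noreudesma-4,11-dien-3-one, via ketol 8 (not isolated)
Conditions: KOH, MeOH, rt → reflux
Reagents that add atoms: none
Why: Intramolecular aldol condensation (second stage of a Robinson annulation) in which the methyl-ketone enolate attacks the ring carbonyl in a 6-exo closure to ketol 8, which loses water by E1cB to the conjugated enone and thereby closes ring A without touching C7 or C10.

Step 4
Reactants: 9 ring A enone
Product: 10 (7S,10S)-15-noreudesma-4,11-diene
Conditions: LiAlH4, AlCl3 (1:3), Et2O, 0 °C → reflux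
Reagents that add atoms: none
Why: Mixed-hydride hydrogenolysis in which the enone is reduced to the allylic aluminate, ionises to the allyl cation and takes hydride at the less hindered C3 terminus, so the C4=C5 bond stays in place and no stereocentre is touched.

Step 5
Reactants: 10 diene
Product: 12 (7S,10S)-15-noreudesm-4-en-11-ol, via organomercurial 11 (not isolated)
Conditions: Hg(OAc)2 (1.0 equiv), THF/H2O, rt; then NaBH4, 3 M aq NaOH
Reagents that add atoms: water, SMILES O
Why: Markovnikov oxymercuration–demercuration is much faster for the 1,1-disubstituted isopropenyl alkene than for the hindered trisubstituted C4=C5 bond next to the quaternary carbon, so only the side chain is hydrated to the tertiary alcohol.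

Step 6
Reactants: 12 hydroxy alkene
Product: 14 (5S,7S,10S)-11-hydroxy-15-noreudesman-4-one (trans-decalone), via alkylborane 13 (not isolated)
Conditions: BH3·THF (excess), THF, 0 °C → rt; then Na2Cr2O7, H2SO4, H2O/Et2O, reflux; then K2CO3 (cat.), MeOH, rt
Reagents that add atoms: sodium dichromate Na2Cr2O7 (as chromic acid, supplies the ketone oxygen), SMILES [Na+].[Na+].[O-][Cr](=O)(=O)O[Cr](=O)(=O)[O-]
Why: Hydroboration adds H (to C5) and B (to C4) syn from the face opposite the axial C10 methyl, chromic acid oxidises the C–B bond directly to the ketone (Brown–Garg oxidation), and equilibration at the epimerisable C5 converges any cis-fused material to the more stable trans-decalone (5S).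

Step 7
Reactants: 14 trans-decalone
Product: 16 (5S,7S,10R)-11-(triethylsilyloxy)-15-noreudesm-2-en-4-one, via bis-silyl enol ether 15 (not isolated)
Conditions: LiN(iPr)2 (2.3 equiv), THF, −78 °C; Et3SiCl (2.6 equiv), −78 °C → rt; then Pd(OAc)2 (1.1 equiv), MeCN, rt
Reagents that add atoms: chlorotriethylsilane, SMILES CC[Si](Cl)(CC)CC
Why: Kinetic deprotonation takes the C3 methylene and not the hindered ring-fusion C5–H, and Saegusa–Ito oxidation of the resulting silyl enol ether with Pd(OAc)2 gives the C2=C3 enone, the same pot converting the tertiary alkoxide into its TES ether.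

Step 8
Reactants: 17 phloroglucinol
Product: 18 1,3,5-tris(methoxymethoxy)benzene
Conditions: NaH, MOMCl, DMF, 0 °C → rt
Reagents that add atoms: chloromethyl methyl ether, SMILES COCCl
Why: Williamson etherification of the three phenoxides gives MOM ethers, which are the strongest ortho-directors for the lithiations ahead and can be removed at the end under mild acid.

Step 9
Reactants: 18 tris-MOM arene; 19 isovaleraldehyde
Product: 21 rac-3-methyl-1-[2,4,6-tris(methoxymethoxy)phenyl]butan-1-ol, via aryllithium 20 (not isolated)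
Conditions: n-BuLi (1.05 equiv), THF, 0 °C; then 19, −78 °C → rt; H2O
Reagents that add atoms: none
Why: Directed ortho-metalation between two OMOM groups gives aryllithium 20, whose 1,2-addition to the aldehyde forms the benzylic carbinol as a racemate that is corrected in the next two steps.

Step 10
Reactants: 21 racemic benzylic alcohol
Product: 22 3-methyl-1-[2,4,6-tris(methoxymethoxy)phenyl]butan-1-one
Conditions: Dess–Martin periodinane, pyridine, CH2Cl2, rt
Reagents that add atoms: none
Why: Buffered Dess–Martin oxidation converts the acid-sensitive electron-rich benzylic alcohol into the aryl ketone without ionising it.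

Step 11
Reactants: 22 aryl ketone
Product: 23 (R)-3-methyl-1-[2,4,6-tris(methoxymethoxy)phenyl]butan-1-ol
Conditions: (S)-2-methyl-CBS-oxazaborolidine (0.5 equiv), BH3·SMe2, THF, −20 °C; MeOH quench
Reagents that add atoms: none
Why: Corey–Bakshi–Shibata reduction in which the (S)-oxazaborolidine places the bulky 2,6-disubstituted aryl group as the large substituent and delivers hydride to give the (R)-carbinol.

Step 12
Reactants: 23 (R)-benzylic alcohol
Product: 24 tricarbonyl(η6-arene)chromium complex of 23
Conditions: (η6-naphthalene)Cr(CO)3, THF, 70 °C, dark, argon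
Reagents that add atoms: (η6-naphthalene)Cr(CO)3, SMILES c1ccc2ccccc2c1.[C-]#[O+].[C-]#[O+].[C-]#[O+].[Cr]
Why: Arene exchange from the labile naphthalene complex puts Cr(CO)3 on the electron-rich ring under mild conditions, and since the arene is symmetric about its C1′–C4′ axis a single complex forms in which the benzylic centre is untouched and no longer ionises spontaneously.

Step 13
Reactants: 24 complexed (R)-alcohol
Product: 25 tricarbonyl(η6-arene)chromium complex of (R)-3-methyl-1-[2,4,6-tris(methoxymethoxy)phenyl]butyl acetate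
Conditions: Ac2O, pyridine, DMAP (cat.), CH2Cl2, rt, dark
Reagents that add atoms: acetic anhydride, SMILES CC(=O)OC(C)=O
Why: DMAP-catalysed acylation turns the hydroxyl into a leaving group with retention, since the C–O bond is not broken.

Step 14
Reactants: 16 decalenone; 25 complexed (R)-acetate
Product: 28 (1S,5S,7S,10R)-1-{(1S)-3-methyl-1-[2,4,6-tris(methoxymethoxy)phenyl]butyl}-11-(triethylsilyloxy)-15-noreudesm-2-en-4-one, via silyl dienol ether 26 (not isolated), via chromium-complexed adduct 27 (not isolated)
Conditions: 16 (1.5 equiv), Et3SiOTf, Et3N, CH2Cl2, 0 °C → rt, then pentane and filtration; then 25, BF3·OEt2, CH2Cl2, −78 °C; then air, sunlight, Et2O, rt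
Reagents that add atoms: none
Why: Vinylogous Mukaiyama-type SN1 alkylation in which γ-enolisation gives the through-conjugated dienol ether 26, BF3 ionises the acetate anti to chromium to a configurationally stable Cr(CO)3-stabilised benzylic cation that is attacked from the exo face (net retention, giving 9′S) by the γ-carbon C1 on the face opposite the axial C10 methyl (giving 1S), and air/light then removes the metal.

Step 15
Reactants: 28 coupled enone
Product: 29 (1S,5S,7S,10R)-1-{(1S)-3-methyl-1-[2,4,6-tris(methoxymethoxy)phenyl]butyl}-11-(triethylsilyloxy)-15-noreudesman-4-one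
Conditions: H2 (1 atm), Pd/C, EtOAc, rt
Reagents that add atoms: none
Why: Heterogeneous hydrogenation saturates the disubstituted enone C=C without creating a stereocentre and leaves the MOM ethers, the silyl ether and the ketone intact.

Step 16
Reactants: 29 saturated ketone
Product: 30 (1S,4R,5S,7S,10R)-1-{(1S)-3-methyl-1-[2,4,6-tris(methoxymethoxy)phenyl]butyl}-11-(triethylsilyloxy)eudesman-4-ol
Conditions: MeLi (3 equiv), Et2O, −78 → 0 °C; H2O
Reagents that add atoms: methyllithium, SMILES [Li]C
Why: 1,2-Addition of methyllithium to the trans-decalone follows the equatorial trajectory because axial attack is blocked by the 1,3-diaxial C10 methyl, so the new hydroxyl is axial and cis to that methyl (4R).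

Step 17
Reactants: 30 protected diol
Product: 32 (1S,4R,5S,7S,10R)-1-[(1S)-1-(3,5-diformyl-2,4,6-trihydroxyphenyl)-3-methylbutyl]eudesmane-4,11-diol (target), via protected dialdehyde 31 (not isolated)
Conditions: n-BuLi (2.4 equiv), TMEDA, THF, 0 °C; DMF (1.4 equiv); n-BuLi (1.6 equiv), 0 °C; DMF (excess), 0 °C → rt; then 2 M aq HCl, THF, rt
Reagents that add atoms: N,N-dimethylformamide, SMILES CN(C)C=O
Why: Two successive directed ortho-lithiations at the ring positions flanked by two OMOM groups, each quenched with DMF (the first formyl group staying masked as its lithium hemiaminal during the second lithiation), give the dialdehyde, and aqueous acid then hydrolyses the three MOM acetals and the TES ether without touching any stereocentre.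

## Compound list

1 | (S)-(+)-carvone | CC1=CC[C@@H](CC1=O)C(C)=C | starting material
2 | (2S,5S)-dihydrocarvone (trans; some 2-epimer present) | C[C@H]1CC[C@@H](CC1=O)C(C)=C | intermediate
3 | (S)-(−)-1-phenylethylamine | C[C@H](N)c1ccccc1 | starting material
4 | methyl vinyl ketone | CC(=O)C=C | starting material
5 | N-[(S)-1-phenylethyl] imine of dihydrocarvone | CC1CC[C@@H](CC1=N[C@@H](C)c1ccccc1)C(C)=C | intermediate
6 | imine of the Michael adduct (quaternary carbon R) | CC(=O)CC[C@@]1(C)CC[C@H](C(C)=C)CC1=N[C@@H](C)c1ccccc1 | intermediate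
7 | (2R,5S)-2-methyl-2-(3-oxobutyl)-5-(prop-1-en-2-yl)cyclohexan-1-one | CC(=O)CC[C@@]1(C)CC[C@H](C(C)=C)CC1=O | intermediate
8 | 5-hydroxy-15-noreudesm-11-en-3-one (ketol; C5 not defined, C7 and C10 as in 9) | O=C1CC[C@@]2(C)CC[C@H](C(C)=C)CC2(O)C1 | intermediate
9 | (7S,10R)-15-noreudesma-4,11-dien-3-one | O=C1CC[C@@]2(C)CC[C@H](C(C)=C)CC2=C1 | intermediate
10 | (7S,10S)-15-noreudesma-4,11-diene | C1CC[C@@]2(C)CC[C@H](C(C)=C)CC2=C1 | intermediate
11 | 12-(acetoxymercurio)-15-noreudesm-4-en-11-ol (C11 epimers) | C1CC[C@@]2(C)CC[C@H](C(C)(O)C[Hg]OC(C)=O)CC2=C1 | intermediate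
12 | (7S,10S)-15-noreudesm-4-en-11-ol | C1CC[C@@]2(C)CC[C@H](C(C)(C)O)CC2=C1 | intermediate
13 | C4 alkylborane, drawn as RBH2 (B on C4 and H on C5 cis to each other, trans to the C10 methyl) | [BH2][C@H]1CCC[C@@]2(C)CC[C@H](C(C)(C)O)C[C@H]12 | intermediate
14 | (5S,7S,10S)-11-hydroxy-15-noreudesman-4-one | O=C1CCC[C@@]2(C)CC[C@H](C(C)(C)O)C[C@H]12 | intermediate
15 | 4,11-bis(triethylsilyloxy)-15-noreudesm-3-ene (silyl enol ether) | CC[Si](CC)(CC)OC1=CCC[C@@]2(C)CC[C@H](C(C)(C)O[Si](CC)(CC)CC)C[C@H]12 | intermediate
16 | (5S,7S,10R)-11-(triethylsilyloxy)-15-noreudesm-2-en-4-one | O=C1C=CC[C@@]2(C)CC[C@H](C(C)(C)O[Si](CC)(CC)CC)C[C@H]12 | intermediate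
17 | phloroglucinol | Oc1cc(O)cc(O)c1 | starting material
18 | 1,3,5-tris(methoxymethoxy)benzene | COCOc1cc(OCOC)cc(OCOC)c1 | intermediate
19 | isovaleraldehyde (3-methylbutanal) | CC(C)CC=O | starting material
20 | 2,4,6-tris(methoxymethoxy)phenyllithium | [Li]c1c(OCOC)cc(OCOC)cc1OCOC | intermediate
21 | rac-3-methyl-1-[2,4,6-tris(methoxymethoxy)phenyl]butan-1-ol | CC(C)CC(O)c1c(OCOC)cc(OCOC)cc1OCOC | intermediate
22 | 3-methyl-1-[2,4,6-tris(methoxymethoxy)phenyl]butan-1-one | CC(C)CC(=O)c1c(OCOC)cc(OCOC)cc1OCOC | intermediate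
23 | (R)-3-methyl-1-[2,4,6-tris(methoxymethoxy)phenyl]butan-1-ol | CC(C)C[C@@H](O)c1c(OCOC)cc(OCOC)cc1OCOC | intermediate
24 | tricarbonyl(η6-arene)chromium complex of 23 | CC(C)C[C@@H](O)c1c(OCOC)cc(OCOC)cc1OCOC.[C-]#[O+].[C-]#[O+].[C-]#[O+].[Cr] | intermediate
25 | tricarbonyl(η6-arene)chromium complex of the (R)-acetate | CC(C)C[C@@H](OC(C)=O)c1c(OCOC)cc(OCOC)cc1OCOC.[C-]#[O+].[C-]#[O+].[C-]#[O+].[Cr] | intermediate
26 | (5S,7S,10R)-4,11-bis(triethylsilyloxy)-15-noreudesma-1,3-diene (silyl dienol ether) | CC[Si](CC)(CC)OC1=CC=C[C@@]2(C)CC[C@H](C(C)(C)O[Si](CC)(CC)CC)C[C@H]12 | intermediate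
27 | tricarbonyl(η6-arene)chromium complex of 28 | CC(C)C[C@H](c3c(OCOC)cc(OCOC)cc3OCOC)[C@@H]1C=CC(=O)[C@H]2C[C@@H](C(C)(C)O[Si](CC)(CC)CC)CC[C@]12C.[C-]#[O+].[C-]#[O+].[C-]#[O+].[Cr] | intermediate
28 | (1S,5S,7S,10R)-1-{(1S)-3-methyl-1-[2,4,6-tris(methoxymethoxy)phenyl]butyl}-11-(triethylsilyloxy)-15-noreudesm-2-en-4-one | CC(C)C[C@H](c3c(OCOC)cc(OCOC)cc3OCOC)[C@@H]1C=CC(=O)[C@H]2C[C@@H](C(C)(C)O[Si](CC)(CC)CC)CC[C@]12C | intermediate
29 | (1S,5S,7S,10R)-1-{(1S)-3-methyl-1-[2,4,6-tris(methoxymethoxy)phenyl]butyl}-11-(triethylsilyloxy)-15-noreudesman-4-one | CC(C)C[C@H](c3c(OCOC)cc(OCOC)cc3OCOC)[C@@H]1CCC(=O)[C@H]2C[C@@H](C(C)(C)O[Si](CC)(CC)CC)CC[C@]12C | intermediate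
30 | (1S,4R,5S,7S,10R)-1-{(1S)-3-methyl-1-[2,4,6-tris(methoxymethoxy)phenyl]butyl}-11-(triethylsilyloxy)eudesman-4-ol | CC(C)C[C@H](c3c(OCOC)cc(OCOC)cc3OCOC)[C@@H]1CC[C@@](C)(O)[C@H]2C[C@@H](C(C)(C)O[Si](CC)(CC)CC)CC[C@]12C | intermediate
31 | (1S,4R,5S,7S,10R)-1-{(1S)-1-[3,5-diformyl-2,4,6-tris(methoxymethoxy)phenyl]-3-methylbutyl}-11-(triethylsilyloxy)eudesman-4-ol | CC(C)C[C@H](c3c(OCOC)c(C=O)c(OCOC)c(C=O)c3OCOC)[C@@H]1CC[C@@](C)(O)[C@H]2C[C@@H](C(C)(C)O[Si](CC)(CC)CC)CC[C@]12C | intermediate
32 | (1S,4R,5S,7S,10R)-1-[(1S)-1-(3,5-diformyl-2,4,6-trihydroxyphenyl)-3-methylbutyl]eudesmane-4,11-diol (CNP0409870.3) | CC(C)C[C@H](c1c(O)c(C=O)c(O)c(C=O)c1O)[C@@H]1CC[C@@](C)(O)[C@H]2C[C@@H](C(C)(C)O)CC[C@]12C | target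

## Step count and weak points

Total step count: 17. Longest linear sequence: 11 steps (steps 1–7, then 14–17). The arene branch (steps 8–13) is 6 steps and joins at step 14.

The three steps most likely to fail:

Step 14 (fragment coupling). The γ-carbon C1 is neopentyl and the cation is hindered, so α-attack at C3, simple desilylation of 26, or loss of stereospecificity by rotation of the cation could all intrude. The fallback sets out from 16 (with 18 as the arene source) and comes back at 29. Arene 18 is lithiated as in step 9 and quenched with DMF to give 2,4,6-tris(methoxymethoxy)benzaldehyde F3. Dienol ether 26, made from 16 as in step 14, undergoes a BF3·OEt2-mediated vinylogous Mukaiyama aldol addition to F3 at C1, again anti to the C10 methyl, giving the benzylic carbinol F4 as a mixture at C9′. Ionisation of F4 (BF3·OEt2, CH2Cl2, −78 °C) in the presence of methallyltrimethylsilane gives the methallyl adduct F5. Here C9′ is set by 1,2-induction instead of by the chromium template: the free cation adopts the A(1,3)-strain-minimised conformation with C1–H in the cation plane, the quaternary C10 shields one face, and the silane enters on the C2 side, which gives 9′S. Hydrogenation (H2, Pd/C, EtOAc) then saturates both the enone and the methallyl C=C and delivers 29.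

Step 17 (double ortho-lithiation/formylation). The second deprotonation has to take place on a polyanion carrying an alkoxide and a lithium hemiaminal, and may stop at the mono-aldehyde. The fallback sets out from 30 and comes back at 31. Both free ring positions are brominated with NBS (2.1 equiv, MeCN, 0 °C) to give the dibromide F6. After deprotonation of the hydroxyl with MeLi (1 equiv), double bromine–lithium exchange with t-BuLi (4.4 equiv, THF, −78 °C) and a DMF quench give 31, which is isolated and then treated with 2 M aq HCl in THF as in the last stage of step 17.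

Step 4 (mixed-hydride deoxygenation). Hydride may add at C5 of the allyl cation and give the 3-ene, or the isopropenyl group may be affected by the Lewis acid. The fallback sets out from 9 and comes back at 12, so step 5 is skipped. The side chain is hydrated first (Hg(OAc)2, THF/H2O; then NaBH4, NaOH) to give the hydroxy enone F1. F1 is converted with ethane-1,2-dithiol and catalytic I2 in CHCl3 into the dithiolane F2, the C4=C5 bond staying in place. Desulfurisation with Raney Ni in refluxing EtOH then gives 12.

## Further compounds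

F1 | step 4 | (7S,10R)-11-hydroxy-15-noreudesm-4-en-3-one | O=C1CC[C@@]2(C)CC[C@H](C(C)(C)O)CC2=C1
F2 | step 4 | 3,3-(ethylenedithio)-15-noreudesm-4-en-11-ol (1,3-dithiolane of F1) | S1CCSC12CC[C@@]3(C)CC[C@H](C(C)(C)O)CC3=C2
F3 | step 14 | 2,4,6-tris(methoxymethoxy)benzaldehyde | COCOc1cc(OCOC)c(C=O)c(OCOC)c1
F4 | step 14 | 1-{hydroxy[2,4,6-tris(methoxymethoxy)phenyl]methyl}-11-(triethylsilyloxy)-15-noreudesm-2-en-4-one (C9′ epimers) | OC(c3c(OCOC)cc(OCOC)cc3OCOC)[C@@H]1C=CC(=O)[C@H]2C[C@@H](C(C)(C)O[Si](CC)(CC)CC)CC[C@]12C
F5 | step 14 | (1S,5S,7S,10R)-1-{(1S)-3-methyl-1-[2,4,6-tris(methoxymethoxy)phenyl]but-3-enyl}-11-(triethylsilyloxy)-15-noreudesm-2-en-4-one | CC(=C)C[C@H](c3c(OCOC)cc(OCOC)cc3OCOC)[C@@H]1C=CC(=O)[C@H]2C[C@@H](C(C)(C)O[Si](CC)(CC)CC)CC[C@]12C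
F6 | step 17 | (1S,4R,5S,7S,10R)-1-{(1S)-1-[3,5-dibromo-2,4,6-tris(methoxymethoxy)phenyl]-3-methylbutyl}-11-(triethylsilyloxy)eudesman-4-ol | CC(C)C[C@H](c3c(OCOC)c(Br)c(OCOC)c(Br)c3OCOC)[C@@H]1CC[C@@](C)(O)[C@H]2C[C@@H](C(C)(C)O[Si](CC)(CC)CC)CC[C@]12C
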